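**Plan**

1. Retrosynthetic cuts: the C3–CH2 bond of the lactone (enolate benzylation) separates a ring-A benzylic bromide carrying the open-chain diol from an (R)-4-substituted butyrolactone. The lactone goes back through a Stobbe half-ester to an aryl aldehyde and dimethyl succinate, the dihydrobenzofuran is cut at O1–C2, and each diarylpropane unit is cut at the aldol C–C bond between an arylacetyl imide and a vanillin ether.
2. Enabling feature: C2 of the dihydrobenzofuran is benzylic, lies para to the free phenol of its guaiacyl ring, and is bonded to O1, the oxygen of the phenol ortho to C3a on the bromo-methoxy ring. The O1–C2 bond is therefore what forms when that phenol adds to a p-quinone methide.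
3. Forward order: one Claisen-derived phenol (2-allyl-4-bromo-6-methoxyphenol) feeds both halves. In the MOM series a boron aldol and LiBH4 give the diol, acid closes the dihydrofuran (ring 1), and the bromide is taken via aldehyde, Stobbe condensation, hydrogenation and reduction to the lactone (ring 2). In the benzyl series an anti aldol gives the open-chain diol, which is silylated and turned into the benzylic bromide; enolate alkylation joins the halves, then fluoride and hydrogenolysis unmask the target.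
4. Stereochemistry: dihydrofuran C3 comes from the boron aldol on the (S)-oxazolidinone and C2 from trans ring closure under control of C3. Lactone C4 comes from Rh/(S,S)-Et-DuPhos hydrogenation and C3 from trans alkylation. The open-chain C1/C2 pair comes from a magnesium-catalysed anti aldol on the same (S)-auxiliary, whose chelated enolate reacts on the opposite face.
5. The open-chain diol of the target could itself undergo the acid closure, so it is carried silylated with benzylated phenols and every step after the fragment union is non-acidic.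

Key step: step 9

Assumption: the target descriptors read from the SMILES are (2S,3R) in the dihydrobenzofuran, (3R,4R) in the lactone and (1S,2S) in the open chain, and the magnesium-catalysed aldol is taken to follow the chelate-controlled facial sense of imide alkylations.

**Route**

Step 1
Reactants: 1 4-bromo-2-methoxyphenol
Product: 2 1-(allyloxy)-4-bromo-2-methoxybenzene
Conditions: allyl bromide, K2CO3, acetone, reflux
Reagents that add atoms: allyl bromide, C=CCBr
Why: Williamson ether synthesis, in which the potassium phenoxide displaces bromide from the allylic halide by SN2 and no stereocenter is involved.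

Step 2
Reactants: 2 1-(allyloxy)-4-bromo-2-methoxybenzene
Product: 4 2-allyl-4-bromo-6-methoxyphenol, via Claisen dienone 3 (not isolated)
Conditions: N,N-diethylaniline, 200 °C
Reagents that add atoms: none
Why: Aromatic Claisen rearrangement, whose [3,3] shift can only reach the single free ortho carbon (the other ortho carbon carries OMe and the para carbon carries Br) before the dienone tautomerises to the phenol.

Step 3
Reactants: 4 2-allyl-4-bromo-6-methoxyphenol
Product: 5 1-allyl-5-bromo-3-methoxy-2-(methoxymethoxy)benzene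
Conditions: NaH, MOMCl, THF–DMF, 0 °C → rt
Reagents that add atoms: chloromethyl methyl ether, COCCl
Why: Phenol O-alkylation to a MOM acetal, which the hindered sodium phenoxide forms readily with the unhindered chloromethyl ether and which survives base, hydride and boron reagents but leaves with acid in step 9.

Step 4
Reactants: 5 1-allyl-5-bromo-3-methoxy-2-(methoxymethoxy)benzene
Product: 7 2-[5-bromo-3-methoxy-2-(methoxymethoxy)phenyl]acetic acid, via arylacetaldehyde 6 (not isolated)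
Conditions: O3, CH2Cl2, −78 °C; PPh3, → rt; then NaClO2, NaH2PO4, 2-methyl-2-butene, t-BuOH–H2O, rt
Reagents that add atoms: ozone, [O-][O+]=O; sodium chlorite, [Na+].[O-]Cl=O
Why: Ozonolysis with reductive work-up followed by Pinnick oxidation, in which ozone consumes the isolated terminal alkene far faster than the arene and buffered chlorite with an HOCl scavenger oxidises the sensitive crude aldehyde without harming the MOM ether.

Step 5
Reactants: 7 2-[5-bromo-3-methoxy-2-(methoxymethoxy)phenyl]acetic acid; 8 (S)-4-benzyl-2-oxazolidinone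
Product: 10 (4S)-4-benzyl-3-{2-[5-bromo-3-methoxy-2-(methoxymethoxy)phenyl]acetyl}-1,3-oxazolidin-2-one, via mixed pivalic anhydride 9 (not isolated)
Conditions: PivCl, Et3N, THF, −20 °C; then 8, LiCl, −20 °C → rt
Reagents that add atoms: none
Why: N-acylation of the oxazolidinone through a mixed anhydride, where the shielded pivaloyl carbonyl directs attack to the arylacetyl carbonyl and the auxiliary stereocenter is untouched.

Step 6
Reactants: 11 vanillin
Product: 12 3-methoxy-4-(methoxymethoxy)benzaldehyde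
Conditions: MOMCl, i-Pr2NEt, CH2Cl2, 0 °C → rt
Reagents that add atoms: chloromethyl methyl ether, COCCl
Why: Phenol protection as a MOM acetal by O-alkylation, chosen so that this phenol is released in the same acid pot that closes the ring.

Step 7
Reactants: 10 MOM-series arylacetyl imide; 12 3-methoxy-4-(methoxymethoxy)benzaldehyde
Product: 13 (4S)-4-benzyl-3-{(2S,3S)-2-[5-bromo-3-methoxy-2-(methoxymethoxy)phenyl]-3-hydroxy-3-[3-methoxy-4-(methoxymethoxy)phenyl]propanoyl}-1,3-oxazolidin-2-one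
Conditions: n-Bu2BOTf, i-Pr2NEt, CH2Cl2, 0 °C; 12, −78 → 0 °C; then pH 7 buffer, MeOH, H2O2, 0 °C
Reagents that add atoms: none
Why: Evans syn aldol reaction, in which the (Z)-boron enolate reacts through a closed chair transition state with the imide dipoles opposed, so the aldehyde meets the enolate face away from the auxiliary benzyl group and the (2S,3S) adduct results; C2 becomes C3 of the dihydrofuran.

Step 8
Reactants: 13 syn aldol adduct
Product: 14 (1S,2R)-2-[5-bromo-3-methoxy-2-(methoxymethoxy)phenyl]-1-[3-methoxy-4-(methoxymethoxy)phenyl]propane-1,3-diol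
Conditions: LiBH4, MeOH (1 equiv), THF, 0 °C
Reagents that add atoms: none
Why: Reductive cleavage of the N-acyloxazolidinone with LiBH4, which reduces the exocyclic imide carbonyl to the primary alcohol at 0 °C without epimerising the benzylic carbon and returns the auxiliary.

Step 9
Reactants: 14 bis-MOM syn diol
Product: 17 4-[(2S,3R)-5-bromo-3-(hydroxymethyl)-7-methoxy-2,3-dihydro-1-benzofuran-2-yl]-2-methoxyphenol, via bis-phenol diol 15 (not isolated), via p-quinone methide 16 (not isolated)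
Conditions: HCl (1 M in MeOH), 40 °C
Reagents that add atoms: none
Why: Acidic methanol first cleaves both MOM acetals to the bis-phenol diol 15, whose benzylic hydroxyl is protonated and expelled with the push of the para phenol to give the planar p-quinone methide 16, so the carbinol configuration from the aldol is erased. The ortho phenol of the bromo ring then adds to the exocyclic methide carbon (intramolecular oxa-1,6-conjugate addition) and the guaiacyl ring re-aromatises, which forms O1–C2. The closest known reaction is the acid-promoted cyclisation of 1-(4-hydroxyaryl)-2-(2-hydroxyaryl)propane-1,3-diols to trans-2-aryl-3-(hydroxymethyl)-2,3-dihydrobenzofurans. The five-membered ring closes in the 5-exo-trig mode. The new C2 stereocenter is controlled by the existing C3 center from step 7: the phenol takes the methide face that puts the aryl group trans to CH2OH, and since the addition is reversible under acid the more stable trans (2S,3R) isomer should accumulate. The step needs phenol oxygen over other nucleophiles and trans over cis, which the substrate secures because the primary alcohol could only form an oxetane, methanol adducts re-ionise under the same acid, and the phenol sits exactly five atoms from the methide carbon.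

Step 10
Reactants: 17 dihydrobenzofuran bromide with free phenol and primary alcohol
Product: 19 {[(2S,3R)-2-[4-(benzyloxy)-3-methoxyphenyl]-5-bromo-7-methoxy-2,3-dihydro-1-benzofuran-3-yl]methoxy}(tert-butyl)dimethylsilane, via monobenzyl ether 18 (not isolated)
Conditions: BnBr, K2CO3, DMF, rt; then TBSCl, imidazole, rt
Reagents that add atoms: benzyl bromide, BrCc1ccccc1; tert-butyldimethylsilyl chloride, CC(C)(C)[Si](C)(C)Cl
Why: Chemoselective Williamson benzylation followed by silyl ether formation, since carbonate deprotonates only the phenol, which is capped before the ring can reopen, and imidazole/TBSCl then silylates the primary alcohol without touching either stereocenter.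

Step 11
Reactants: 19 benzyl/TBS-protected dihydrobenzofuran bromide
Product: 20 (2S,3R)-2-[4-(benzyloxy)-3-methoxyphenyl]-3-{[(tert-butyldimethylsilyl)oxy]methyl}-7-methoxy-2,3-dihydro-1-benzofuran-5-carbaldehyde
Conditions: n-BuLi, THF, −78 °C; DMF, −78 → 0 °C; H2O
Reagents that add atoms: N,N-dimethylformamide, CN(C)C=O
Why: Bromine–lithium exchange followed by formylation of the aryllithium with DMF, where exchange at −78 °C outruns any deprotonation and the aldehyde is released only on aqueous work-up.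

Step 12
Reactants: 20 dihydrobenzofuran aldehyde; 21 dimethyl succinate
Product: 22 (3E)-4-{(2S,3R)-2-[4-(benzyloxy)-3-methoxyphenyl]-3-{[(tert-butyldimethylsilyl)oxy]methyl}-7-methoxy-2,3-dihydro-1-benzofuran-5-yl}-3-(methoxycarbonyl)but-3-enoic acid
Conditions: NaOMe, MeOH, reflux; then 1 M HCl to pH 3
Reagents that add atoms: none
Why: Stobbe condensation, in which the succinate enolate condenses with the non-enolisable aldehyde and the sequence ends irreversibly in the carboxylate of the (E)-arylidene half-ester, with the benzyl and silyl ethers stable to methoxide.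

Step 13
Reactants: 22 (E)-arylidene succinate half-ester
Product: 23 (3R)-4-{(2S,3R)-2-[4-(benzyloxy)-3-methoxyphenyl]-3-{[(tert-butyldimethylsilyl)oxy]methyl}-7-methoxy-2,3-dihydro-1-benzofuran-5-yl}-3-(methoxycarbonyl)butanoic acid
Conditions: H2 (5 bar), [Rh(cod)((S,S)-Et-DuPhos)]BF4 (1 mol %), Et3N (1 equiv), MeOH, rt
Reagents that add atoms: none
Why: Rhodium-catalysed asymmetric hydrogenation of an itaconate-type half-ester, in which the carboxylate arm chelates monovalent rhodium and the (S,S)-ligand is the enantiomer expected to turn (E)-arylidene succinates into (R)-benzylsuccinates, while benzyl ethers are inert to the homogeneous catalyst.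

Step 14
Reactants: 23 (R)-benzylsuccinate half-ester
Product: 25 (4R)-4-({(2S,3R)-2-[4-(benzyloxy)-3-methoxyphenyl]-3-{[(tert-butyldimethylsilyl)oxy]methyl}-7-methoxy-2,3-dihydro-1-benzofuran-5-yl}methyl)oxolan-2-one, via hydroxy acid 24 (not isolated)
Conditions: KOH (1 equiv), EtOH; then CaCl2, NaBH4, EtOH, −10 °C → rt; then 1 M HCl to pH 3, rt
Reagents that add atoms: none
Why: Chemoselective ester reduction with Ca(BH4)2 beside a carboxylate salt followed by acid-induced lactonisation, so the ester carbon becomes the OCH2 of the lactone and the stereocenter from step 13 is carried over unchanged as C4.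

Step 15
Reactants: 4 2-allyl-4-bromo-6-methoxyphenol
Product: 26 1-allyl-2-(benzyloxy)-5-bromo-3-methoxybenzene
Conditions: BnBr, K2CO3, DMF, 50 °C
Reagents that add atoms: benzyl bromide, BrCc1ccccc1
Why: Williamson benzylation of the phenol, which gives a ring-A protecting group that stays on until the neutral hydrogenolysis at the end.

Step 16
Reactants: 26 1-allyl-2-(benzyloxy)-5-bromo-3-methoxybenzene
Product: 28 2-[2-(benzyloxy)-5-bromo-3-methoxyphenyl]acetic acid, via arylacetaldehyde 27 (not isolated)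
Conditions: O3, CH2Cl2, −78 °C; PPh3, → rt; then NaClO2, NaH2PO4, 2-methyl-2-butene, t-BuOH–H2O, rt
Reagents that add atoms: ozone, [O-][O+]=O; sodium chlorite, [Na+].[O-]Cl=O
Why: Ozonolysis with reductive work-up followed by Pinnick oxidation, as in step 4, with the benzyl ether inert to a stoichiometric charge of ozone at −78 °C.

Step 17
Reactants: 28 2-[2-(benzyloxy)-5-bromo-3-methoxyphenyl]acetic acid; 8 (S)-4-benzyl-2-oxazolidinone
Product: 30 (4S)-4-benzyl-3-{2-[2-(benzyloxy)-5-bromo-3-methoxyphenyl]acetyl}-1,3-oxazolidin-2-one, via mixed pivalic anhydride 29 (not isolated)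
Conditions: PivCl, Et3N, THF, −20 °C; then 8, LiCl, −20 °C → rt
Reagents that add atoms: none
Why: N-acylation of the oxazolidinone through a mixed anhydride, as in step 5.

Step 18
Reactants: 30 benzyl-series arylacetyl imide; 31 4-(benzyloxy)-3-methoxybenzaldehyde
Product: 33 (4S)-4-benzyl-3-{(2R,3S)-2-[2-(benzyloxy)-5-bromo-3-methoxyphenyl]-3-[4-(benzyloxy)-3-methoxyphenyl]-3-hydroxypropanoyl}-1,3-oxazolidin-2-one, via TMS ether 32 (not isolated)
Conditions: MgCl2 (0.2 equiv), Et3N, TMSCl, EtOAc, rt; then 1 M HCl, THF, 0 °C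
Reagents that add atoms: none
Why: Magnesium halide-catalysed direct anti aldol reaction of an N-acyloxazolidinone, in which the chelated (Z)-magnesium enolate is attacked on the face opposite the auxiliary benzyl group (the sense of imide alkylations, opposite to step 7) through a boat-like transition state that places the aryl groups anti, and TMSCl traps the aldolate so that the (2R,3S) adduct should persist.

Step 19
Reactants: 33 anti aldol adduct
Product: 34 (1S,2S)-2-[2-(benzyloxy)-5-bromo-3-methoxyphenyl]-1-[4-(benzyloxy)-3-methoxyphenyl]propane-1,3-diol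
Conditions: LiBH4, MeOH (1 equiv), THF, 0 °C
Reagents that add atoms: none
Why: Reductive cleavage of the N-acyloxazolidinone with LiBH4, as in step 8, which keeps both stereocenters and returns the auxiliary.

Step 20
Reactants: 34 anti diol
Product: 35 bis-TBS ether of the (1S,2S)-diol
Conditions: TBSOTf, 2,6-lutidine, CH2Cl2, −78 → 0 °C
Reagents that add atoms: tert-butyldimethylsilyl trifluoromethanesulfonate, CC(C)(C)[Si](C)(C)OS(=O)(=O)C(F)(F)F
Why: Silyl ether formation with a silyl triflate, reactive enough to cap the hindered benzylic hydroxyl as well as the primary one, so the diol is masked by groups that fluoride removes without acid.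

Step 21
Reactants: 35 bis-TBS aryl bromide
Product: 36 4-(benzyloxy)-3-{(1S,2S)-1-[4-(benzyloxy)-3-methoxyphenyl]-1,3-bis[(tert-butyldimethylsilyl)oxy]propan-2-yl}-5-methoxybenzaldehyde
Conditions: n-BuLi, THF, −78 °C; DMF, −78 → 0 °C; H2O
Reagents that add atoms: N,N-dimethylformamide, CN(C)C=O
Why: Bromine–lithium exchange followed by formylation with DMF, as in step 11, with silyl and benzyl ethers inert at −78 °C.

Step 22
Reactants: 36 ring-A aldehyde
Product: 37 (4-(benzyloxy)-3-{(1S,2S)-1-[4-(benzyloxy)-3-methoxyphenyl]-1,3-bis[(tert-butyldimethylsilyl)oxy]propan-2-yl}-5-methoxyphenyl)methanol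
Conditions: NaBH4, THF–MeOH, 0 °C
Reagents that add atoms: none
Why: Hydride reduction of an aromatic aldehyde with NaBH4, which touches no other group in the molecule.

Step 23
Reactants: 37 ring-A benzylic alcohol
Product: 38 4-(benzyloxy)-3-{(1S,2S)-1-[4-(benzyloxy)-3-methoxyphenyl]-1,3-bis[(tert-butyldimethylsilyl)oxy]propan-2-yl}-5-methoxybenzyl bromide
Conditions: CBr4, PPh3, CH2Cl2, 0 °C
Reagents that add atoms: carbon tetrabromide, BrC(Br)(Br)Br
Why: Appel reaction, which converts the primary benzylic alcohol into the bromide under neutral conditions that spare the silyl ethers; the bromide would be used at once.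

Step 24
Reactants: 25 (R)-lactone; 38 ring-A benzylic bromide
Product: 39 (3R,4R)-3-(4-(benzyloxy)-3-{(1S,2S)-1-[4-(benzyloxy)-3-methoxyphenyl]-1,3-bis[(tert-butyldimethylsilyl)oxy]propan-2-yl}-5-methoxybenzyl)-4-({(2S,3R)-2-[4-(benzyloxy)-3-methoxyphenyl]-3-{[(tert-butyldimethylsilyl)oxy]methyl}-7-methoxy-2,3-dihydro-1-benzofuran-5-yl}methyl)oxolan-2-one
Conditions: LiN(SiMe3)2, THF, −78 °C; then 38, −78 → −30 °C
Reagents that add atoms: none
Why: Diastereoselective alkylation of a lactone enolate, in which the lithium enolate of the 4-substituted butyrolactone is benzylated on the face anti to the C4 substituent and so gives the trans (3R,4R) lactone, as is usual for dibenzylbutyrolactones.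

Step 25
Reactants: 39 fully protected coupled lactone
Product: 40 (3R,4R)-3-(4-(benzyloxy)-3-{(1S,2S)-1-[4-(benzyloxy)-3-methoxyphenyl]-1,3-dihydroxypropan-2-yl}-5-methoxybenzyl)-4-({(2S,3R)-2-[4-(benzyloxy)-3-methoxyphenyl]-3-(hydroxymethyl)-7-methoxy-2,3-dihydro-1-benzofuran-5-yl}methyl)oxolan-2-one
Conditions: n-Bu4NF, AcOH, THF, 0 °C → rt
Reagents that add atoms: none
Why: Fluoride-mediated desilylation buffered with acetic acid, which removes the three TBS groups while the phenols are still benzylated, so neither a quinone methide nor a phenoxide can form and the trans lactone is not disturbed.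

Step 26
Reactants: 40 tris-benzyl ether triol
Product: 41 (3R,4R)-4-{[(2S,3R)-2-(4-hydroxy-3-methoxyphenyl)-3-(hydroxymethyl)-7-methoxy-2,3-dihydro-1-benzofuran-5-yl]methyl}-3-{3-[(1S,2S)-1,3-dihydroxy-1-(4-hydroxy-3-methoxyphenyl)propan-2-yl]-4-hydroxy-5-methoxybenzyl}oxolan-2-one
Conditions: H2 (1 atm), 10% Pd/C, EtOAc–EtOH, rt
Reagents that add atoms: none
Why: Hydrogenolysis of three aryl benzyl ethers over Pd/C under neutral, acid-free conditions, which is fast enough that the benzylic C–O bonds of the dihydrofuran and of the free carbinol should survive and which leaves the acid-sensitive open-chain diol unclosed.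

**Compound list**

1 | 4-bromo-2-methoxyphenol | COc1cc(Br)ccc1O | starting material
2 | 1-(allyloxy)-4-bromo-2-methoxybenzene | C=CCOc1ccc(Br)cc1OC | intermediate
3 | 6-allyl-4-bromo-2-methoxycyclohexa-2,4-dien-1-one | O=C1C(OC)=CC(Br)=CC1CC=C | intermediate
4 | 2-allyl-4-bromo-6-methoxyphenol | C=CCc1cc(Br)cc(OC)c1O | intermediate
5 | 1-allyl-5-bromo-3-methoxy-2-(methoxymethoxy)benzene | C=CCc1cc(Br)cc(OC)c1OCOC | intermediate
6 | 2-[5-bromo-3-methoxy-2-(methoxymethoxy)phenyl]acetaldehyde | O=CCc1cc(Br)cc(OC)c1OCOC | intermediate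
7 | 2-[5-bromo-3-methoxy-2-(methoxymethoxy)phenyl]acetic acid | OC(=O)Cc1cc(Br)cc(OC)c1OCOC | intermediate
8 | (S)-4-benzyl-2-oxazolidinone | O=C1N[C@@H](Cc2ccccc2)CO1 | starting material
9 | 2-[5-bromo-3-methoxy-2-(methoxymethoxy)phenyl]acetic 2,2-dimethylpropanoic anhydride | CC(C)(C)C(=O)OC(=O)Cc1cc(Br)cc(OC)c1OCOC | intermediate
10 | (4S)-4-benzyl-3-{2-[5-bromo-3-methoxy-2-(methoxymethoxy)phenyl]acetyl}-1,3-oxazolidin-2-one | O=C1OC[C@H](Cc2ccccc2)N1C(=O)Cc1cc(Br)cc(OC)c1OCOC | intermediate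
11 | vanillin (4-hydroxy-3-methoxybenzaldehyde) | O=Cc1ccc(O)c(OC)c1 | starting material
12 | 3-methoxy-4-(methoxymethoxy)benzaldehyde | O=Cc1ccc(OCOC)c(OC)c1 | intermediate
13 | (4S)-4-benzyl-3-{(2S,3S)-2-[5-bromo-3-methoxy-2-(methoxymethoxy)phenyl]-3-hydroxy-3-[3-methoxy-4-(methoxymethoxy)phenyl]propanoyl}-1,3-oxazolidin-2-one | COc1cc([C@@H](O)[C@@H](C(=O)N2[C@@H](Cc3ccccc3)COC2=O)c2cc(Br)cc(OC)c2OCOC)ccc1OCOC | intermediate
14 | (1S,2R)-2-[5-bromo-3-methoxy-2-(methoxymethoxy)phenyl]-1-[3-methoxy-4-(methoxymethoxy)phenyl]propane-1,3-diol | COc1cc([C@@H](O)[C@@H](CO)c2cc(Br)cc(OC)c2OCOC)ccc1OCOC | intermediate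
15 | (1S,2R)-2-(5-bromo-2-hydroxy-3-methoxyphenyl)-1-(4-hydroxy-3-methoxyphenyl)propane-1,3-diol | COc1cc([C@@H](O)[C@@H](CO)c2cc(Br)cc(OC)c2O)ccc1O | intermediate
16 | 4-[(2R)-2-(5-bromo-2-hydroxy-3-methoxyphenyl)-3-hydroxypropylidene]-2-methoxycyclohexa-2,5-dien-1-one | OC[C@@H](c1cc(Br)cc(OC)c1O)C=C1C=CC(=O)C(OC)=C1 | intermediate
17 | 4-[(2S,3R)-5-bromo-3-(hydroxymethyl)-7-methoxy-2,3-dihydro-1-benzofuran-2-yl]-2-methoxyphenol | Brc1cc(OC)c2c(c1)[C@H](CO)[C@@H](c1ccc(O)c(OC)c1)O2 | intermediate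
18 | [(2S,3R)-2-[4-(benzyloxy)-3-methoxyphenyl]-5-bromo-7-methoxy-2,3-dihydro-1-benzofuran-3-yl]methanol | Brc1cc(OC)c2c(c1)[C@H](CO)[C@@H](c1ccc(OCc3ccccc3)c(OC)c1)O2 | intermediate
19 | {[(2S,3R)-2-[4-(benzyloxy)-3-methoxyphenyl]-5-bromo-7-methoxy-2,3-dihydro-1-benzofuran-3-yl]methoxy}(tert-butyl)dimethylsilane | Brc1cc(OC)c2c(c1)[C@H](CO[Si](C)(C)C(C)(C)C)[C@@H](c1ccc(OCc3ccccc3)c(OC)c1)O2 | intermediate
20 | (2S,3R)-2-[4-(benzyloxy)-3-methoxyphenyl]-3-{[(tert-butyldimethylsilyl)oxy]methyl}-7-methoxy-2,3-dihydro-1-benzofuran-5-carbaldehyde | O=Cc1cc(OC)c2c(c1)[C@H](CO[Si](C)(C)C(C)(C)C)[C@@H](c1ccc(OCc3ccccc3)c(OC)c1)O2 | intermediate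
21 | dimethyl succinate | COC(=O)CCC(=O)OC | starting material
22 | (3E)-4-{(2S,3R)-2-[4-(benzyloxy)-3-methoxyphenyl]-3-{[(tert-butyldimethylsilyl)oxy]methyl}-7-methoxy-2,3-dihydro-1-benzofuran-5-yl}-3-(methoxycarbonyl)but-3-enoic acid | OC(=O)C/C(C(=O)OC)=C\c1cc(OC)c2c(c1)[C@H](CO[Si](C)(C)C(C)(C)C)[C@@H](c1ccc(OCc3ccccc3)c(OC)c1)O2 | intermediate
23 | (3R)-4-{(2S,3R)-2-[4-(benzyloxy)-3-methoxyphenyl]-3-{[(tert-butyldimethylsilyl)oxy]methyl}-7-methoxy-2,3-dihydro-1-benzofuran-5-yl}-3-(methoxycarbonyl)butanoic acid | OC(=O)C[C@H](C(=O)OC)Cc1cc(OC)c2c(c1)[C@H](CO[Si](C)(C)C(C)(C)C)[C@@H](c1ccc(OCc3ccccc3)c(OC)c1)O2 | intermediate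
24 | (3R)-4-{(2S,3R)-2-[4-(benzyloxy)-3-methoxyphenyl]-3-{[(tert-butyldimethylsilyl)oxy]methyl}-7-methoxy-2,3-dihydro-1-benzofuran-5-yl}-3-(hydroxymethyl)butanoic acid | OC(=O)C[C@H](CO)Cc1cc(OC)c2c(c1)[C@H](CO[Si](C)(C)C(C)(C)C)[C@@H](c1ccc(OCc3ccccc3)c(OC)c1)O2 | intermediate
25 | (4R)-4-({(2S,3R)-2-[4-(benzyloxy)-3-methoxyphenyl]-3-{[(tert-butyldimethylsilyl)oxy]methyl}-7-methoxy-2,3-dihydro-1-benzofuran-5-yl}methyl)oxolan-2-one | O=C1C[C@@H](Cc2cc(OC)c3c(c2)[C@H](CO[Si](C)(C)C(C)(C)C)[C@@H](c2ccc(OCc4ccccc4)c(OC)c2)O3)CO1 | intermediate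
26 | 1-allyl-2-(benzyloxy)-5-bromo-3-methoxybenzene | C=CCc1cc(Br)cc(OC)c1OCc1ccccc1 | intermediate
27 | 2-[2-(benzyloxy)-5-bromo-3-methoxyphenyl]acetaldehyde | O=CCc1cc(Br)cc(OC)c1OCc1ccccc1 | intermediate
28 | 2-[2-(benzyloxy)-5-bromo-3-methoxyphenyl]acetic acid | OC(=O)Cc1cc(Br)cc(OC)c1OCc1ccccc1 | intermediate
29 | 2-[2-(benzyloxy)-5-bromo-3-methoxyphenyl]acetic 2,2-dimethylpropanoic anhydride | CC(C)(C)C(=O)OC(=O)Cc1cc(Br)cc(OC)c1OCc1ccccc1 | intermediate
30 | (4S)-4-benzyl-3-{2-[2-(benzyloxy)-5-bromo-3-methoxyphenyl]acetyl}-1,3-oxazolidin-2-one | O=C1OC[C@H](Cc2ccccc2)N1C(=O)Cc1cc(Br)cc(OC)c1OCc1ccccc1 | intermediate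
31 | 4-(benzyloxy)-3-methoxybenzaldehyde | O=Cc1ccc(OCc2ccccc2)c(OC)c1 | starting material
32 | (4S)-4-benzyl-3-{(2R,3S)-2-[2-(benzyloxy)-5-bromo-3-methoxyphenyl]-3-[4-(benzyloxy)-3-methoxyphenyl]-3-[(trimethylsilyl)oxy]propanoyl}-1,3-oxazolidin-2-one | COc1cc([C@@H](O[Si](C)(C)C)[C@H](C(=O)N2[C@@H](Cc3ccccc3)COC2=O)c2cc(Br)cc(OC)c2OCc2ccccc2)ccc1OCc1ccccc1 | intermediate
33 | (4S)-4-benzyl-3-{(2R,3S)-2-[2-(benzyloxy)-5-bromo-3-methoxyphenyl]-3-[4-(benzyloxy)-3-methoxyphenyl]-3-hydroxypropanoyl}-1,3-oxazolidin-2-one | COc1cc([C@@H](O)[C@H](C(=O)N2[C@@H](Cc3ccccc3)COC2=O)c2cc(Br)cc(OC)c2OCc2ccccc2)ccc1OCc1ccccc1 | intermediate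
34 | (1S,2S)-2-[2-(benzyloxy)-5-bromo-3-methoxyphenyl]-1-[4-(benzyloxy)-3-methoxyphenyl]propane-1,3-diol | COc1cc([C@@H](O)[C@H](CO)c2cc(Br)cc(OC)c2OCc2ccccc2)ccc1OCc1ccccc1 | intermediate
35 | {[(1S,2S)-2-[2-(benzyloxy)-5-bromo-3-methoxyphenyl]-1-[4-(benzyloxy)-3-methoxyphenyl]propane-1,3-diyl]bis(oxy)}bis[tert-butyl(dimethyl)silane] | COc1cc([C@@H](O[Si](C)(C)C(C)(C)C)[C@H](CO[Si](C)(C)C(C)(C)C)c2cc(Br)cc(OC)c2OCc2ccccc2)ccc1OCc1ccccc1 | intermediate
36 | 4-(benzyloxy)-3-{(1S,2S)-1-[4-(benzyloxy)-3-methoxyphenyl]-1,3-bis[(tert-butyldimethylsilyl)oxy]propan-2-yl}-5-methoxybenzaldehyde | COc1cc([C@@H](O[Si](C)(C)C(C)(C)C)[C@H](CO[Si](C)(C)C(C)(C)C)c2cc(C=O)cc(OC)c2OCc2ccccc2)ccc1OCc1ccccc1 | intermediate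
37 | (4-(benzyloxy)-3-{(1S,2S)-1-[4-(benzyloxy)-3-methoxyphenyl]-1,3-bis[(tert-butyldimethylsilyl)oxy]propan-2-yl}-5-methoxyphenyl)methanol | COc1cc([C@@H](O[Si](C)(C)C(C)(C)C)[C@H](CO[Si](C)(C)C(C)(C)C)c2cc(CO)cc(OC)c2OCc2ccccc2)ccc1OCc1ccccc1 | intermediate
38 | 4-(benzyloxy)-3-{(1S,2S)-1-[4-(benzyloxy)-3-methoxyphenyl]-1,3-bis[(tert-butyldimethylsilyl)oxy]propan-2-yl}-5-methoxybenzyl bromide | COc1cc([C@@H](O[Si](C)(C)C(C)(C)C)[C@H](CO[Si](C)(C)C(C)(C)C)c2cc(CBr)cc(OC)c2OCc2ccccc2)ccc1OCc1ccccc1 | intermediate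
39 | (3R,4R)-3-(4-(benzyloxy)-3-{(1S,2S)-1-[4-(benzyloxy)-3-methoxyphenyl]-1,3-bis[(tert-butyldimethylsilyl)oxy]propan-2-yl}-5-methoxybenzyl)-4-({(2S,3R)-2-[4-(benzyloxy)-3-methoxyphenyl]-3-{[(tert-butyldimethylsilyl)oxy]methyl}-7-methoxy-2,3-dihydro-1-benzofuran-5-yl}methyl)oxolan-2-one | COc1cc([C@@H](O[Si](C)(C)C(C)(C)C)[C@H](CO[Si](C)(C)C(C)(C)C)c2cc(C[C@H]3C(=O)OC[C@@H]3Cc3cc(OC)c4c(c3)[C@H](CO[Si](C)(C)C(C)(C)C)[C@@H](c3ccc(OCc5ccccc5)c(OC)c3)O4)cc(OC)c2OCc2ccccc2)ccc1OCc1ccccc1 | intermediate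
40 | (3R,4R)-3-(4-(benzyloxy)-3-{(1S,2S)-1-[4-(benzyloxy)-3-methoxyphenyl]-1,3-dihydroxypropan-2-yl}-5-methoxybenzyl)-4-({(2S,3R)-2-[4-(benzyloxy)-3-methoxyphenyl]-3-(hydroxymethyl)-7-methoxy-2,3-dihydro-1-benzofuran-5-yl}methyl)oxolan-2-one | COc1cc([C@@H](O)[C@H](CO)c2cc(C[C@H]3C(=O)OC[C@@H]3Cc3cc(OC)c4c(c3)[C@H](CO)[C@@H](c3ccc(OCc5ccccc5)c(OC)c3)O4)cc(OC)c2OCc2ccccc2)ccc1OCc1ccccc1 | intermediate
41 | (3R,4R)-4-{[(2S,3R)-2-(4-hydroxy-3-methoxyphenyl)-3-(hydroxymethyl)-7-methoxy-2,3-dihydro-1-benzofuran-5-yl]methyl}-3-{3-[(1S,2S)-1,3-dihydroxy-1-(4-hydroxy-3-methoxyphenyl)propan-2-yl]-4-hydroxy-5-methoxybenzyl}oxolan-2-one (CNP0186558.2) | COc1cc([C@@H](O)[C@H](CO)c2cc(C[C@H]3C(=O)OC[C@@H]3Cc3cc(OC)c4c(c3)[C@H](CO)[C@@H](c3ccc(O)c(OC)c3)O4)cc(OC)c2O)ccc1O | target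

**Step count**

Total: 26 steps. Longest linear sequence: 16 steps (steps 1–5, 7–14, 24–26).

**Steps most likely to fail, with fallbacks**

Step 18. Under soft enolisation the aryl-stabilised magnesium enolate may add with poor anti or facial selectivity, or the aldolate may revert before it is silylated and so scramble C2. The fallback sets the two centers by a boron syn aldol in the enantiomeric auxiliary series and then inverts the carbinol. It sets out from acid 28 and comes back at 35.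
- Acid 28, through its mixed anhydride 29, would be joined to (R)-4-benzyl-2-oxazolidinone to give (4R)-4-benzyl-3-{2-[2-(benzyloxy)-5-bromo-3-methoxyphenyl]acetyl}-1,3-oxazolidin-2-one F1.
- The n-Bu2BOTf/i-Pr2NEt aldol of F1 with 31 should give the (2R,3R) syn aldol adduct F2, and LiBH4 would reduce it to the (1R,2S)-diol F3.
- TBSCl/imidazole would silylate only the primary hydroxyl to give the primary mono-TBS ether F4.
- A Mitsunobu reaction (4-nitrobenzoic acid, PPh3, diisopropyl azodicarboxylate) would invert the benzylic carbinol to the (1S) 4-nitrobenzoate F5.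
- K2CO3 in MeOH would release the (1S,2S) mono-TBS alcohol F6, which TBSOTf/2,6-lutidine converts into 35.

Step 24. The electron-rich, hindered benzylic bromide may ionise or decompose faster than the lactone enolate captures it, or proton transfer between enolate and product may lead to double alkylation. The fallback replaces the SN2 step by aldol addition, elimination and conjugate reduction. It sets out from lactone 25 and aldehyde 36 and comes back at 39.
- The lithium enolate of 25 (LiN(SiMe3)2, THF, −78 °C) would add to 36 to give the β-hydroxy lactone F7 as a mixture of epimers.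
- MsCl/Et3N would convert F7 into the mesylate F8, and DBU would eliminate it to the (E)-α-arylidene lactone F9.
- NiCl2·6H2O/NaBH4 in MeOH–THF would reduce the conjugated double bond, and DBU would equilibrate C3 to the more stable trans lactone 39.

Step 12. Hot methoxide may open the dihydrofuran by β-elimination of the ring oxygen, which now sits para to a formyl group, or the condensation may stall on the hindered aldehyde. The fallback builds the lactone by auxiliary-controlled alkylation of a succinate imide. It sets out from aldehyde 20 and comes back at 25.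
- NaBH4 would reduce 20 to the dihydrobenzofuran benzylic alcohol F10, and CBr4/PPh3 would give the dihydrobenzofuran benzylic bromide F11.
- The sodium enolate (NaN(SiMe3)2, THF, −78 °C) of the known imide (R)-4-benzyl-3-(4-tert-butoxy-4-oxobutanoyl)oxazolidin-2-one would be alkylated by F11 on the face opposite the auxiliary benzyl group to give the (R)-configured alkylated succinate imide F12.
- LiBH4 would cleave the auxiliary to the hydroxy tert-butyl ester F13, and pyridinium p-toluenesulfonate in warm toluene would lactonise it to 25.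

Further compounds
F1 | step 18 | (4R)-4-benzyl-3-{2-[2-(benzyloxy)-5-bromo-3-methoxyphenyl]acetyl}-1,3-oxazolidin-2-one | O=C1OC[C@@H](Cc2ccccc2)N1C(=O)Cc1cc(Br)cc(OC)c1OCc1ccccc1
F2 | step 18 | (4R)-4-benzyl-3-{(2R,3R)-2-[2-(benzyloxy)-5-bromo-3-methoxyphenyl]-3-[4-(benzyloxy)-3-methoxyphenyl]-3-hydroxypropanoyl}-1,3-oxazolidin-2-one | COc1cc([C@H](O)[C@H](C(=O)N2[C@H](Cc3ccccc3)COC2=O)c2cc(Br)cc(OC)c2OCc2ccccc2)ccc1OCc1ccccc1
F3 | step 18 | (1R,2S)-2-[2-(benzyloxy)-5-bromo-3-methoxyphenyl]-1-[4-(benzyloxy)-3-methoxyphenyl]propane-1,3-diol | COc1cc([C@H](O)[C@H](CO)c2cc(Br)cc(OC)c2OCc2ccccc2)ccc1OCc1ccccc1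
F4 | step 18 | (1R,2S)-2-[2-(benzyloxy)-5-bromo-3-methoxyphenyl]-1-[4-(benzyloxy)-3-methoxyphenyl]-3-[(tert-butyldimethylsilyl)oxy]propan-1-ol | COc1cc([C@H](O)[C@H](CO[Si](C)(C)C(C)(C)C)c2cc(Br)cc(OC)c2OCc2ccccc2)ccc1OCc1ccccc1
F5 | step 18 | (1S,2S)-2-[2-(benzyloxy)-5-bromo-3-methoxyphenyl]-1-[4-(benzyloxy)-3-methoxyphenyl]-3-[(tert-butyldimethylsilyl)oxy]propyl 4-nitrobenzoate | COc1cc([C@@H](OC(=O)c2ccc(cc2)[N+](=O)[O-])[C@H](CO[Si](C)(C)C(C)(C)C)c2cc(Br)cc(OC)c2OCc2ccccc2)ccc1OCc1ccccc1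
F6 | step 18 | (1S,2S)-2-[2-(benzyloxy)-5-bromo-3-methoxyphenyl]-1-[4-(benzyloxy)-3-methoxyphenyl]-3-[(tert-butyldimethylsilyl)oxy]propan-1-ol | COc1cc([C@@H](O)[C@H](CO[Si](C)(C)C(C)(C)C)c2cc(Br)cc(OC)c2OCc2ccccc2)ccc1OCc1ccccc1
F7 | step 24 | (4R)-3-[(4-(benzyloxy)-3-{(1S,2S)-1-[4-(benzyloxy)-3-methoxyphenyl]-1,3-bis[(tert-butyldimethylsilyl)oxy]propan-2-yl}-5-methoxyphenyl)(hydroxy)methyl]-4-({(2S,3R)-2-[4-(benzyloxy)-3-methoxyphenyl]-3-{[(tert-butyldimethylsilyl)oxy]methyl}-7-methoxy-2,3-dihydro-1-benzofuran-5-yl}methyl)oxolan-2-one (epimers at C3 and the carbinol carbon) | COc1cc([C@@H](O[Si](C)(C)C(C)(C)C)[C@H](CO[Si](C)(C)C(C)(C)C)c2cc(C(O)C3C(=O)OC[C@@H]3Cc3cc(OC)c4c(c3)[C@H](CO[Si](C)(C)C(C)(C)C)[C@@H](c3ccc(OCc5ccccc5)c(OC)c3)O4)cc(OC)c2OCc2ccccc2)ccc1OCc1ccccc1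
F8 | step 24 | methanesulfonate of F7 at the new carbinol | COc1cc([C@@H](O[Si](C)(C)C(C)(C)C)[C@H](CO[Si](C)(C)C(C)(C)C)c2cc(C(OS(C)(=O)=O)C3C(=O)OC[C@@H]3Cc3cc(OC)c4c(c3)[C@H](CO[Si](C)(C)C(C)(C)C)[C@@H](c3ccc(OCc5ccccc5)c(OC)c3)O4)cc(OC)c2OCc2ccccc2)ccc1OCc1ccccc1
F9 | step 24 | (3E,4R)-3-(4-(benzyloxy)-3-{(1S,2S)-1-[4-(benzyloxy)-3-methoxyphenyl]-1,3-bis[(tert-butyldimethylsilyl)oxy]propan-2-yl}-5-methoxybenzylidene)-4-({(2S,3R)-2-[4-(benzyloxy)-3-methoxyphenyl]-3-{[(tert-butyldimethylsilyl)oxy]methyl}-7-methoxy-2,3-dihydro-1-benzofuran-5-yl}methyl)oxolan-2-one | COc1cc([C@@H](O[Si](C)(C)C(C)(C)C)[C@H](CO[Si](C)(C)C(C)(C)C)c2cc(/C=C3/C(=O)OC[C@@H]3Cc3cc(OC)c4c(c3)[C@H](CO[Si](C)(C)C(C)(C)C)[C@@H](c3ccc(OCc5ccccc5)c(OC)c3)O4)cc(OC)c2OCc2ccccc2)ccc1OCc1ccccc1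
F10 | step 12 | [(2S,3R)-2-[4-(benzyloxy)-3-methoxyphenyl]-3-{[(tert-butyldimethylsilyl)oxy]methyl}-7-methoxy-2,3-dihydro-1-benzofuran-5-yl]methanol | OCc1cc(OC)c2c(c1)[C@H](CO[Si](C)(C)C(C)(C)C)[C@@H](c1ccc(OCc3ccccc3)c(OC)c1)O2
F11 | step 12 | {[(2S,3R)-2-[4-(benzyloxy)-3-methoxyphenyl]-5-(bromomethyl)-7-methoxy-2,3-dihydro-1-benzofuran-3-yl]methoxy}(tert-butyl)dimethylsilane | BrCc1cc(OC)c2c(c1)[C@H](CO[Si](C)(C)C(C)(C)C)[C@@H](c1ccc(OCc3ccccc3)c(OC)c1)O2
F12 | step 12 | tert-butyl (3R)-4-[(4R)-4-benzyl-2-oxo-1,3-oxazolidin-3-yl]-3-({(2S,3R)-2-[4-(benzyloxy)-3-methoxyphenyl]-3-{[(tert-butyldimethylsilyl)oxy]methyl}-7-methoxy-2,3-dihydro-1-benzofuran-5-yl}methyl)-4-oxobutanoate | O=C1OC[C@@H](Cc2ccccc2)N1C(=O)[C@@H](CC(=O)OC(C)(C)C)Cc1cc(OC)c2c(c1)[C@H](CO[Si](C)(C)C(C)(C)C)[C@@H](c1ccc(OCc3ccccc3)c(OC)c1)O2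
F13 | step 12 | tert-butyl (3R)-4-{(2S,3R)-2-[4-(benzyloxy)-3-methoxyphenyl]-3-{[(tert-butyldimethylsilyl)oxy]methyl}-7-methoxy-2,3-dihydro-1-benzofuran-5-yl}-3-(hydroxymethyl)butanoate | OC[C@@H](CC(=O)OC(C)(C)C)Cc1cc(OC)c2c(c1)[C@H](CO[Si](C)(C)C(C)(C)C)[C@@H](c1ccc(OCc3ccccc3)c(OC)c1)O2
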